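The ratio of Q gained to J gained in the theta run was not one number, and I used its climb to rank these flasks.

| flask | X | L | G | remark | time |
|---|---|---|---|---|---|
| theta | 0.10 M | 1.2 equiv | 0.030 M | run made earlier |  |
| alpha | 0.10 M | 1.2 equiv | 0.015 M | run made earlier |  |
| delta | 0.10 M | 1.2 equiv | 0.022 M | run made earlier |  |
| south-east | 0.10 M (fed, over 1.5 h) | 1.20 equiv | 0.0300 M | all else is in the flask from the start; the feed brings no volume worth counting | 4.0 h |
| east | 0.10 M | 1.20 equiv | 0.0300 M | everything together at the start | 4.0 h |
| south-west | 0.10 M (in portions, 3, over 1.5 h) | 1.20 equiv | 0.0300 M | first portion at the start, last at 1.5 h | 4.0 h |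
| north-east | 0.10 M | 1.20 equiv (fed, over 10 min) | 0.0300 M | all else is in the flask from the start; the feed brings no volume worth counting | 4.0 h |
| west | 0.10 M | 1.20 equiv (fed, over 1.5 h) | 0.0300 M | all else is in the flask from the start; the feed brings no volume worth counting | 4.0 h |

| run | time / h | Q / % | J / % |
|---|---|---|---|
| theta | 0.667 | 25.4 | 11.8 |
| theta | 1.33 | 40.8 | 14.5 |
| theta | 2.00 | 49.2 | 17.3 |
| theta | 2.50 | 53.6 | 16.2 |
| theta | 3.00 | 55.2 | 16.3 |
| theta | 4.00 | 59.6 | 17.5 |
| alpha | 0.333 | 12.0 | 6.5 |
| alpha | 0.500 | 20.8 | 9.4 |
| alpha | 0.833 | 34.1 | 14.0 |
| alpha | 1.33 | 45.9 | 15.0 |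
| alpha | 2.50 | 59.3 | 18.3 |
| alpha | 4.00 | 65.9 | 19.0 |
| delta | 0.250 | 8.6 | 4.1 |
| delta | 0.833 | 32.2 | 13.5 |
| delta | 1.33 | 43.1 | 15.4 |
| delta | 2.00 | 52.4 | 17.4 |
| delta | 3.00 | 59.4 | 17.3 |
| delta | 4.00 | 62.8 | 17.1 |

(standard deviation of a reading: 0.5 percentage points)

- a species is counted by the X in it: one J counts as two
- a reading or a percentage of Q counts all its forms, free or not

- the best flask by share of Q in Q plus J; "all alike" if 1.5 percentage points covers them all (south-east / east / south-west / north-east / west / all alike)
- share of Q in Q plus J at the end, south-east
- share of Q in Q plus J at the end, east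
- share of Q in Q plus J at the end, south-west
- share of Q in Q plus J at the end, north-east
- share of Q in Q plus J at the end, west

I followed one molecule of X. I supposed that L activates it and that the activated molecule then meets a fork. It closes to Q, or it takes a second X and gives J, which holds two X. In the first stretch of theta, up to 0.667 h, the readings show Q gaining 2.15 for each unit of J. In the middle, up to 1.33 h, the odds read 5.70, higher than before, with the scatter of the readings on that figure. Between 2.00 h and 4.00 h, Q gained 10 percentage points, while the gain of J, 0.2 points, lay inside the scatter.

So I took the odds to be a constant over x, where x is the fraction of the X charge still free. A batch carries x down from one, so as a rough figure I gave the average molecule an x of 0.5. Theta's final Q over J, times 0.5, gave 1.70. I called this the fork number, the odds of Q over J at x of one, a selectivity factor. Alpha, with half the G, gave 1.73, though its Q plus J was 85 points against 77 points in theta.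

The share of Q is then one over one plus mean x over the fork number. East repeats theta, so I expected 77.3%. North-east and west hold the X from the start and meter L, so I kept mean x at 0.5 and expected that same share. The first portion in south-west starts at x of a third, which gives 91.1% for that portion. I expected later portions to land on leftover X and pull the share of the whole flask below that. I ranked south-west and south-east above east.

The forecast named south-east, with 84% for south-east, 77.5% for east, 83% for south-west, 78.5% for north-east and 82% for west. Its ground was “X feeding does best because L feed loses time to G”. We parted on west, where its figure was higher than mine.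

The flask put south-west first: south-west 84.2%, south-east 82.5%, east 78.0%, north-east 77.9%, west 76.2%.

    E ⇌ Q, rate k1*(cs1 - [Q]) while solid is left; crystals form when [Q] > cs1 (solubility = 35.0 mM, k = 20.3 h⁻¹)
    X + Z → J (k = 10.7 L mol⁻¹ h⁻¹)
    X + L → Z (k = 12.7 L mol⁻¹ h⁻¹)
    Z → Q (k = 3.09 h⁻¹)
    G + Z → D (k = 45.3 L mol⁻¹ h⁻¹)

By the fork number, the share of west means a mean x of 0.531, about half, and that of south-west means 0.319. The neighbour of west with 0.040 M of X kept 28.0% of its X free, so I put its mean x on the same scale at 0.256. The fork number gives 86.9%, and that flask gave 85.9%. South-west had not come to rest: X stood at 10.2% after 4.00 h and 0% after 40.0 h, ten times as long, while Q, all forms counted, rose from 59.7% to 69.3% and the share reached 85.8%.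

(All runs were generated by integration from invented constants; noise was put on by code.)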